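**Plan**

- Retrosynthesis: the O-benzyl and O-MOM groups are removed last. The bridging CH2 is traced back to a diaryl ketone, which is cut between the carbonyl carbon and ring B C4 (ring B aryllithium 24 plus the ring C lactone 13).
- Ring C carries the bridge carbon on C1, the arylethyl chain on C2, OH on C4 and OMe on C6. With the bridge carbon read as a carboxyl carbon this is an orsellinate-type tetraketide ring, so it is cut at C1–C2 and unfolds to diketo-dioxinone 10.
- The chain of 10 is cut between the two ketone units (dianion of keto-dioxinone 9 plus Weinreb amide 6 from ferulic acid). Bibenzyl 23 is cut at the ring B aryl–CH2 bond (B-alkyl Suzuki coupling of a vanillin-derived styrene).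
- Forward: chain assembly (steps 1–5), ring C by aldol aromatization (step 6), bibenzyl 23 (steps 8–11), union at the future bridge carbon (step 12), then O-methylation, MOM removal, C=O to CH2 and hydrogenolysis (steps 13–16).
- Rings A, B and D are bought as arenes; ring C is the only ring that is built.
- Stereochemistry: the target has no stereocentre, so nothing has to be controlled.

Key step: step 6

Remark on the chemistry: ring A is the 4-hydroxy-3-methoxyphenyl ring on the ring B side and ring D the one on the ring C side. The only stereocentres on the way (aldol adduct 11, fallback carbinols) are racemic and are destroyed again.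

**Route**

Step 1
Reactants: 1 ferulic acid
Product: 2 3-(4-hydroxy-3-methoxyphenyl)propanoic acid
Conditions: H2 (1 atm), 10% Pd/C, MeOH, rt
Reagents that add atoms: none
Why: Heterogeneous catalytic hydrogenation saturates the cinnamate C=C, while the arene, the acid and the phenol are inert under these conditions.

Step 2
Reactants: 2 3-(4-hydroxy-3-methoxyphenyl)propanoic acid; 3 benzyl bromide
Product: 4 benzyl 3-[4-(benzyloxy)-3-methoxyphenyl]propanoate
Conditions: BnBr (2.3 equiv), K2CO3, DMF, 50 °C
Reagents that add atoms: benzyl bromide (3), BrCc1ccccc1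
Why: Williamson-type O-alkylation of phenoxide and carboxylate in one operation protects the ring D phenol and gives an ester that serves as the acyl donor of step 3.

Step 3
Reactants: 4 benzyl 3-[4-(benzyloxy)-3-methoxyphenyl]propanoate; 5 N,O-dimethylhydroxylamine hydrochloride
Product: 6 3-[4-(benzyloxy)-3-methoxyphenyl]-N-methoxy-N-methylpropanamide
Conditions: MeNHOMe·HCl, i-PrMgCl, THF, −20 → 0 °C
Reagents that add atoms: N,O-dimethylhydroxylamine hydrochloride (5), CNOC.Cl
Why: Direct ester-to-Weinreb-amide aminolysis by the chloromagnesium amide formed in the flask; the aryl benzyl ether is untouched and benzyl alcohol is the only organic by-product.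

Step 4
Reactants: 7 2,2,6-trimethyl-4H-1,3-dioxin-4-one; 8 acetyl chloride
Product: 9 2,2-dimethyl-6-(2-oxopropyl)-4H-1,3-dioxin-4-one
Conditions: LiN(SiMe3)2, THF, −78 °C; then AcCl (0.5 equiv), −78 °C; aq. NH4Cl
Reagents that add atoms: acetyl chloride (8), CC(Cl)=O
Why: Vinylogous Claisen-type C-acylation of the lithium dienolate at the 6-methyl carbon; half an equivalent of AcCl is used because the more acidic product consumes a second equivalent of dienolate.

Step 5
Reactants: 9 2,2-dimethyl-6-(2-oxopropyl)-4H-1,3-dioxin-4-one; 6 3-[4-(benzyloxy)-3-methoxyphenyl]-N-methoxy-N-methylpropanamide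
Product: 10 6-{6-[4-(benzyloxy)-3-methoxyphenyl]-2,4-dioxohexyl}-2,2-dimethyl-4H-1,3-dioxin-4-one
Conditions: i-Pr2NLi (LDA, 2.2 equiv), THF, −78 °C; then 6, −78 → −20 °C; aq. NH4Cl; used without long storage
Reagents that add atoms: none
Why: Claisen-type C-acylation of the keto-dioxinone dianion at its terminal, more reactive enolate carbon with a Weinreb amide, whose chelated tetrahedral adduct survives until work-up so that the reaction should stop at the 1,3-diketone.

Step 6
Reactants: 10 6-{6-[4-(benzyloxy)-3-methoxyphenyl]-2,4-dioxohexyl}-2,2-dimethyl-4H-1,3-dioxin-4-one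
Product: 12 5-{2-[4-(benzyloxy)-3-methoxyphenyl]ethyl}-7-hydroxy-2,2-dimethyl-4H-1,3-benzodioxin-4-one, via cyclic aldol adduct 11 (not isolated)
Conditions: Et3N, CH2Cl2, rt; then dilute HCl (MeOH), rt
Reagents that add atoms: none
Why: Et3N deprotonates the doubly activated methylene next to the dioxinone, and the dienolate attacks through the dioxinone C5 carbon (future ring C C1) on the distal ketone (future C2) in an intramolecular aldol addition to give 11; acid then removes water and the remaining ring ketone enolises to the arene with a free 7-OH. The closest known reaction type is the biomimetic aldol aromatization of diketo-dioxinones to acetonide-protected resorcylates. Ring C, the only ring formed, closes in a 6-(enolexo)-exo-trig mode with the oxygen of the attacked carbonyl outside the new ring. The carbinol centre of 11 is racemic and vanishes on dehydration, so no stereocentre has to be controlled. The step needs C-cyclisation between C5 and the distal ketone instead of O-cyclisation to a pyranone or a Claisen closure; the acetonide mask keeps the carboxyl terminus from acting as an acyl donor at room temperature, and no other nucleophile–electrophile pair of 10 can give a six-membered carbocycle. The same mask leaves the C7 oxygen free while the C8a oxygen and the carbonyl stay locked, which differentiates the two ring C oxygens as the target requires (OH at C4, OMe at C6).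

Step 7
Reactants: 12 5-{2-[4-(benzyloxy)-3-methoxyphenyl]ethyl}-7-hydroxy-2,2-dimethyl-4H-1,3-benzodioxin-4-one; 3 benzyl bromide
Product: 13 7-(benzyloxy)-5-{2-[4-(benzyloxy)-3-methoxyphenyl]ethyl}-2,2-dimethyl-4H-1,3-benzodioxin-4-one
Conditions: BnBr, K2CO3, acetone, reflux
Reagents that add atoms: benzyl bromide (3), BrCc1ccccc1
Why: Williamson etherification of the only free phenol, which is acidic because it is para to the lactone carbonyl; the salicylate acetonide is stable to K2CO3.

Step 8
Reactants: 14 vanillin; 3 benzyl bromide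
Product: 15 4-(benzyloxy)-3-methoxybenzaldehyde
Conditions: BnBr, K2CO3, DMF, rt
Reagents that add atoms: benzyl bromide (3), BrCc1ccccc1
Why: Williamson etherification protects the ring A phenol with the same group as rings C and D, so that one hydrogenolysis frees all three at the end.

Step 9
Reactants: 15 4-(benzyloxy)-3-methoxybenzaldehyde; 16 methyltriphenylphosphonium bromide
Product: 17 1-(benzyloxy)-4-ethenyl-2-methoxybenzene
Conditions: Ph3PCH3Br, KOt-Bu, THF, 0 °C → rt
Reagents that add atoms: methyltriphenylphosphonium bromide (16), C[P+](c1ccccc1)(c1ccccc1)c1ccccc1.[Br-]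
Why: Wittig methylenation of a non-enolisable, electron-rich benzaldehyde with the unstabilised ylide gives the styrene.

Step 10
Reactants: 18 3-bromo-5-methoxyphenol; 19 chloromethyl methyl ether
Product: 20 1-bromo-3-methoxy-5-(methoxymethoxy)benzene
Conditions: MOMCl, i-Pr2NEt, CH2Cl2, 0 °C → rt
Reagents that add atoms: chloromethyl methyl ether (19), COCCl
Why: O-alkylation of the phenol with MOMCl installs an acetal ether that later directs the ortho-lithiation and is cleaved by acid independently of the benzyl ethers.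

Step 11
Reactants: 17 1-(benzyloxy)-4-ethenyl-2-methoxybenzene; 21 9-borabicyclo[3.3.1]nonane (9-BBN); 20 1-bromo-3-methoxy-5-(methoxymethoxy)benzene
Product: 23 1-(benzyloxy)-2-methoxy-4-{2-[3-methoxy-5-(methoxymethoxy)phenyl]ethyl}benzene, via B-alkyl-9-BBN borane 22 (not isolated)
Conditions: 9-BBN, THF, 0 °C → rt; then 20, PdCl2(dppf) (3 mol %), aq. K3PO4, DMF, 60 °C
Reagents that add atoms: none
Why: Anti-Markovnikov hydroboration of the styrene followed by B-alkyl Suzuki–Miyaura coupling (oxidative addition of the aryl bromide to zerovalent palladium, base-assisted transmetalation) forms the ring A–CH2CH2–ring B link without any alkene hydrogenation that could endanger the benzyl ether.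

Step 12
Reactants: 23 1-(benzyloxy)-2-methoxy-4-{2-[3-methoxy-5-(methoxymethoxy)phenyl]ethyl}benzene; 13 7-(benzyloxy)-5-{2-[4-(benzyloxy)-3-methoxyphenyl]ethyl}-2,2-dimethyl-4H-1,3-benzodioxin-4-one
Product: 25 {4-(benzyloxy)-2-{2-[4-(benzyloxy)-3-methoxyphenyl]ethyl}-6-hydroxyphenyl}{4-{2-[4-(benzyloxy)-3-methoxyphenyl]ethyl}-2-methoxy-6-(methoxymethoxy)phenyl}methanone, via ring B aryllithium 24 (not isolated)
Conditions: 23 (1.2 equiv), n-BuLi (1.15 equiv), THF, 0 °C, 1 h; then 13 (1.0 equiv), THF, −78 °C → rt; aq. NH4Cl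
Reagents that add atoms: none
Why: Directed ortho-metalation at the one position flanked by OMe and OMOM, then nucleophilic acyl substitution of the salicylate acetonide by the aryllithium; the tetrahedral adduct collapses with loss of acetone to an ortho-phenoxide ketone that is electronically and sterically shielded from a second addition.

Step 13
Reactants: 25 the hydroxy ketone of step 12; 26 iodomethane
Product: 27 {4-(benzyloxy)-2-{2-[4-(benzyloxy)-3-methoxyphenyl]ethyl}-6-methoxyphenyl}{4-{2-[4-(benzyloxy)-3-methoxyphenyl]ethyl}-2-methoxy-6-(methoxymethoxy)phenyl}methanone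
Conditions: MeI, K2CO3, DMF, 40 °C
Reagents that add atoms: iodomethane (26), CI
Why: Williamson methylation of the single free phenol (the ring C oxygen released from the acetonide) sets the C6-OMe of ring C; the diaryl ketone has no enolisable position and the MOM and benzyl ethers are base-stable.

Step 14
Reactants: 27 the methoxy ketone of step 13
Product: 28 {4-(benzyloxy)-2-{2-[4-(benzyloxy)-3-methoxyphenyl]ethyl}-6-methoxyphenyl}{4-{2-[4-(benzyloxy)-3-methoxyphenyl]ethyl}-2-hydroxy-6-methoxyphenyl}methanone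
Conditions: HCl (3 M in MeOH), THF, 40 °C
Reagents that add atoms: none
Why: Acid-catalysed transacetalisation of the MOM ether to methanol frees the ring B phenol; it is done at the ketone stage, where the acyl group deactivates rings B and C towards attack by the formaldehyde equivalent, and benzyl ethers survive.

Step 15
Reactants: 28 the hydroxy ketone of step 14
Product: 29 2-{[4-(benzyloxy)-2-{2-[4-(benzyloxy)-3-methoxyphenyl]ethyl}-6-methoxyphenyl]methyl}-5-{2-[4-(benzyloxy)-3-methoxyphenyl]ethyl}-3-methoxyphenol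
Conditions: Et3SiH (5 equiv), CF3CO2H, CH2Cl2, 0 °C → rt
Reagents that add atoms: none
Why: Ionic hydrogenation: the protonated ketone and then the diarylmethyl cation, both strongly stabilised by the ortho and para oxygen donors of rings B and C, take up hydride from Et3SiH twice to give the bridging CH2, while aryl benzyl ethers should tolerate dilute CF3CO2H at this temperature.

Step 16
Reactants: 29 the tribenzyl ether of step 15
Product: 30 4-{[2-hydroxy-4-[2-(4-hydroxy-3-methoxyphenyl)ethyl]-6-methoxyphenyl]methyl}-3-[2-(4-hydroxy-3-methoxyphenyl)ethyl]-5-methoxyphenol (target)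
Conditions: H2 (1 atm), 10% Pd/C, EtOAc/MeOH, rt
Reagents that add atoms: none
Why: Catalytic hydrogenolysis cleaves the three aryl benzyl ethers under neutral conditions and leaves methyl ethers, the diarylmethane and the bibenzyl chains untouched.

**Compound list**

1 | ferulic acid, (E)-3-(4-hydroxy-3-methoxyphenyl)prop-2-enoic acid | COc1cc(/C=C/C(=O)O)ccc1O | starting material
2 | 3-(4-hydroxy-3-methoxyphenyl)propanoic acid | COc1cc(CCC(=O)O)ccc1O | intermediate
3 | benzyl bromide | BrCc1ccccc1 | starting material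
4 | benzyl 3-[4-(benzyloxy)-3-methoxyphenyl]propanoate | COc1cc(CCC(=O)OCc2ccccc2)ccc1OCc1ccccc1 | intermediate
5 | N,O-dimethylhydroxylamine hydrochloride | CNOC.Cl | starting material
6 | 3-[4-(benzyloxy)-3-methoxyphenyl]-N-methoxy-N-methylpropanamide | COc1cc(CCC(=O)N(C)OC)ccc1OCc1ccccc1 | intermediate
7 | 2,2,6-trimethyl-4H-1,3-dioxin-4-one | CC1=CC(=O)OC(C)(C)O1 | starting material
8 | acetyl chloride | CC(Cl)=O | starting material
9 | 2,2-dimethyl-6-(2-oxopropyl)-4H-1,3-dioxin-4-one | CC(=O)CC1=CC(=O)OC(C)(C)O1 | intermediate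
10 | 6-{6-[4-(benzyloxy)-3-methoxyphenyl]-2,4-dioxohexyl}-2,2-dimethyl-4H-1,3-dioxin-4-one | CC1(C)OC(=O)C=C(CC(=O)CC(=O)CCc2ccc(OCc3ccccc3)c(OC)c2)O1 | intermediate
11 | cyclic aldol adduct (racemic, formed in the flask), 5-{2-[4-(benzyloxy)-3-methoxyphenyl]ethyl}-5-hydroxy-2,2-dimethyl-5,6-dihydro-4H-1,3-benzodioxine-4,7(8H)-dione | CC1(C)OC(=O)C2=C(CC(=O)CC2(O)CCc2ccc(OCc3ccccc3)c(OC)c2)O1 | intermediate
12 | 5-{2-[4-(benzyloxy)-3-methoxyphenyl]ethyl}-7-hydroxy-2,2-dimethyl-4H-1,3-benzodioxin-4-one | CC1(C)OC(=O)c2c(CCc3ccc(OCc4ccccc4)c(OC)c3)cc(O)cc2O1 | intermediate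
13 | 7-(benzyloxy)-5-{2-[4-(benzyloxy)-3-methoxyphenyl]ethyl}-2,2-dimethyl-4H-1,3-benzodioxin-4-one | CC1(C)OC(=O)c2c(CCc3ccc(OCc4ccccc4)c(OC)c3)cc(OCc3ccccc3)cc2O1 | intermediate
14 | vanillin | COc1cc(C=O)ccc1O | starting material
15 | 4-(benzyloxy)-3-methoxybenzaldehyde | COc1cc(C=O)ccc1OCc1ccccc1 | intermediate
16 | methyltriphenylphosphonium bromide | C[P+](c1ccccc1)(c1ccccc1)c1ccccc1.[Br-] | starting material
17 | 1-(benzyloxy)-4-ethenyl-2-methoxybenzene | COc1cc(C=C)ccc1OCc1ccccc1 | intermediate
18 | 3-bromo-5-methoxyphenol | COc1cc(O)cc(Br)c1 | starting material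
19 | chloromethyl methyl ether | COCCl | starting material
20 | 1-bromo-3-methoxy-5-(methoxymethoxy)benzene | COCOc1cc(Br)cc(OC)c1 | intermediate
21 | 9-borabicyclo[3.3.1]nonane (9-BBN) | B1C2CCCC1CCC2 | starting material
22 | 9-{2-[4-(benzyloxy)-3-methoxyphenyl]ethyl}-9-borabicyclo[3.3.1]nonane (formed in the flask) | COc1cc(CCB2C3CCCC2CCC3)ccc1OCc1ccccc1 | intermediate
23 | 1-(benzyloxy)-2-methoxy-4-{2-[3-methoxy-5-(methoxymethoxy)phenyl]ethyl}benzene | COCOc1cc(CCc2ccc(OCc3ccccc3)c(OC)c2)cc(OC)c1 | intermediate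
24 | {4-{2-[4-(benzyloxy)-3-methoxyphenyl]ethyl}-2-methoxy-6-(methoxymethoxy)phenyl}lithium (formed in the flask) | [Li]c1c(OC)cc(CCc2ccc(OCc3ccccc3)c(OC)c2)cc1OCOC | intermediate
25 | {4-(benzyloxy)-2-{2-[4-(benzyloxy)-3-methoxyphenyl]ethyl}-6-hydroxyphenyl}{4-{2-[4-(benzyloxy)-3-methoxyphenyl]ethyl}-2-methoxy-6-(methoxymethoxy)phenyl}methanone | O=C(c1c(O)cc(OCc2ccccc2)cc1CCc1ccc(OCc2ccccc2)c(OC)c1)c1c(OC)cc(CCc2ccc(OCc3ccccc3)c(OC)c2)cc1OCOC | intermediate
26 | iodomethane | CI | starting material
27 | {4-(benzyloxy)-2-{2-[4-(benzyloxy)-3-methoxyphenyl]ethyl}-6-methoxyphenyl}{4-{2-[4-(benzyloxy)-3-methoxyphenyl]ethyl}-2-methoxy-6-(methoxymethoxy)phenyl}methanone | O=C(c1c(OC)cc(OCc2ccccc2)cc1CCc1ccc(OCc2ccccc2)c(OC)c1)c1c(OC)cc(CCc2ccc(OCc3ccccc3)c(OC)c2)cc1OCOC | intermediate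
28 | {4-(benzyloxy)-2-{2-[4-(benzyloxy)-3-methoxyphenyl]ethyl}-6-methoxyphenyl}{4-{2-[4-(benzyloxy)-3-methoxyphenyl]ethyl}-2-hydroxy-6-methoxyphenyl}methanone | O=C(c1c(OC)cc(OCc2ccccc2)cc1CCc1ccc(OCc2ccccc2)c(OC)c1)c1c(OC)cc(CCc2ccc(OCc3ccccc3)c(OC)c2)cc1O | intermediate
29 | 2-{[4-(benzyloxy)-2-{2-[4-(benzyloxy)-3-methoxyphenyl]ethyl}-6-methoxyphenyl]methyl}-5-{2-[4-(benzyloxy)-3-methoxyphenyl]ethyl}-3-methoxyphenol | COc1cc(CCc2cc(O)c(Cc3c(CCc4ccc(OCc5ccccc5)c(OC)c4)cc(OCc4ccccc4)cc3OC)c(OC)c2)ccc1OCc1ccccc1 | intermediate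
30 | 4-{[2-hydroxy-4-[2-(4-hydroxy-3-methoxyphenyl)ethyl]-6-methoxyphenyl]methyl}-3-[2-(4-hydroxy-3-methoxyphenyl)ethyl]-5-methoxyphenol (CNP0079000.0) | COc1cc(CCc2cc(O)c(Cc3c(CCc4ccc(O)c(OC)c4)cc(O)cc3OC)c(OC)c2)ccc1O | target

**Step count**

Total: 16 steps. Longest linear sequence: 11 steps (steps 1, 2, 3, 5, 6, 7, 12, 13, 14, 15, 16, from ferulic acid). Step 4 and steps 8–11 are convergent branches.

**Steps most likely to fail**

Step 12. The aryllithium may act as a base instead of a nucleophile and remove a benzylic proton ortho to the lactone carbonyl. It may also be consumed by the acetone released on collapse of the adduct, or add slowly because both partners are ortho,ortho-disubstituted. The fallback sets out from 13 and uses an aldehyde as the electrophile. Reduction of 13 with i-Bu2AlH (CH2Cl2, −78 °C) opens the acetonide to 4-(benzyloxy)-2-{2-[4-(benzyloxy)-3-methoxyphenyl]ethyl}-6-hydroxybenzaldehyde F1. Methylation (MeI, K2CO3, DMF) gives 4-(benzyloxy)-2-{2-[4-(benzyloxy)-3-methoxyphenyl]ethyl}-6-methoxybenzaldehyde F2. Aryllithium 24, made from 23 as in step 12, adds to this far more electrophilic carbonyl to give the racemic diaryl carbinol {4-(benzyloxy)-2-{2-[4-(benzyloxy)-3-methoxyphenyl]ethyl}-6-methoxyphenyl}{4-{2-[4-(benzyloxy)-3-methoxyphenyl]ethyl}-2-methoxy-6-(methoxymethoxy)phenyl}methanol F3. Oxidation with Dess–Martin periodinane brings the sequence back to the route at ketone 27.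

Step 15. In CF3CO2H the doubly ortho-oxygenated ring B may be protonated at the ipso carbon, which would cleave the aryl–carbonyl (or aryl–carbinol) bond. The reduction may also stall at the carbinol because of congestion, or benzyl ethers may be lost in part. The fallback sets out from 28 and avoids strong acid. Hydride reduction (LiAlH4, THF, 0 °C → rt) gives the racemic benzhydrol {4-(benzyloxy)-2-{2-[4-(benzyloxy)-3-methoxyphenyl]ethyl}-6-methoxyphenyl}{4-{2-[4-(benzyloxy)-3-methoxyphenyl]ethyl}-2-hydroxy-6-methoxyphenyl}methanol F4. Hydrogenolysis (H2, Pd/C, EtOAc/MeOH with a little AcOH) then removes the doubly benzylic, ortho-hydroxy-activated C–OH together with the three benzyl ethers. The sequence comes back to the route at the target 30, without passing through 29.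

Step 5. Proton transfer from the alpha-CH2 of the Weinreb amide to the dianion, O-acylation, or premature aromatization of the sensitive product during isolation may erode the acylation. The fallback sets out from 6 and 9 and builds the same chain at the alcohol oxidation level. Reduction of 6 with i-Bu2AlH (THF, −78 °C) gives 3-[4-(benzyloxy)-3-methoxyphenyl]propanal F5. Aldol addition of the dianion of 9 (LDA, THF, −78 °C) to this aldehyde gives racemic 6-{6-[4-(benzyloxy)-3-methoxyphenyl]-4-hydroxy-2-oxohexyl}-2,2-dimethyl-4H-1,3-dioxin-4-one F6. Oxidation with Dess–Martin periodinane comes back to the route at diketo-dioxinone 10.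

**Further compounds**

F1 | step 12 | 4-(benzyloxy)-2-{2-[4-(benzyloxy)-3-methoxyphenyl]ethyl}-6-hydroxybenzaldehyde | O=Cc1c(O)cc(OCc2ccccc2)cc1CCc1ccc(OCc2ccccc2)c(OC)c1
F2 | step 12 | 4-(benzyloxy)-2-{2-[4-(benzyloxy)-3-methoxyphenyl]ethyl}-6-methoxybenzaldehyde | O=Cc1c(OC)cc(OCc2ccccc2)cc1CCc1ccc(OCc2ccccc2)c(OC)c1
F3 | step 12 | {4-(benzyloxy)-2-{2-[4-(benzyloxy)-3-methoxyphenyl]ethyl}-6-methoxyphenyl}{4-{2-[4-(benzyloxy)-3-methoxyphenyl]ethyl}-2-methoxy-6-(methoxymethoxy)phenyl}methanol (racemic) | OC(c1c(OC)cc(OCc2ccccc2)cc1CCc1ccc(OCc2ccccc2)c(OC)c1)c1c(OC)cc(CCc2ccc(OCc3ccccc3)c(OC)c2)cc1OCOC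
F4 | step 15 | {4-(benzyloxy)-2-{2-[4-(benzyloxy)-3-methoxyphenyl]ethyl}-6-methoxyphenyl}{4-{2-[4-(benzyloxy)-3-methoxyphenyl]ethyl}-2-hydroxy-6-methoxyphenyl}methanol (racemic) | OC(c1c(OC)cc(OCc2ccccc2)cc1CCc1ccc(OCc2ccccc2)c(OC)c1)c1c(OC)cc(CCc2ccc(OCc3ccccc3)c(OC)c2)cc1O
F5 | step 5 | 3-[4-(benzyloxy)-3-methoxyphenyl]propanal | COc1cc(CCC=O)ccc1OCc1ccccc1
F6 | step 5 | 6-{6-[4-(benzyloxy)-3-methoxyphenyl]-4-hydroxy-2-oxohexyl}-2,2-dimethyl-4H-1,3-dioxin-4-one (racemic) | CC1(C)OC(=O)C=C(CC(=O)CC(O)CCc2ccc(OCc3ccccc3)c(OC)c2)O1
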